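**Plan**

1. Locants: ring carbons C1 (C–OH carrying the crotonoyl group), C5 (CH–O-ester), C6 (lactone O–CH), C7 (lactone CH), C8 (CH2), C9 (C=O), C10 (CH–CH3); lactone carbons C11 (α) and C12 (C=O).
2. Enabling feature: in the seven-membered ring the C1 oxygen stands 1,4 to C8, the carbon α to the C9 ketone, and C5–C6–C7 carries oxygen on C5 and C6; the carbocycle is therefore a furan (O, C1, C10, C9, C8) joined across its two α-carbons to a 1-alkoxy-2-oxyallyl unit (C5, C6, C7).
3. Retrosynthetic cuts, in order: the exocyclic C11=CH2 (from a Mannich base), the bond between the side-chain carbonyl carbon and the propenyl group, the C8–O bond of an oxygen bridge (reductive), the C5 ester, the lactone C6–O and C7–C11 bonds, and last C1–C5 and C7–C8 by (4+3) cycloaddition.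
4. Forward order of rings: furan, then 8-oxabicyclo[3.2.1]octenone (seven-membered ring closed, oxygen bridge C1–O–C8), then trans γ-lactone on C6–C7, then bridge cut to the free cycloheptanone, then side chain and methylene lactone completed.
5. Stereochemistry: a 1-phenylethyl ether on the cation fixes C1, C5 and C8 in the cycloaddition; C7 comes from alkylation and equilibration, C6 from exo hydride delivery followed by SN2 inversion, C10 from exo hydroboration followed by equilibration to the exo methyl in the rigid bicycle; the ester centre is bought as (R)-2-methylbutanoic acid.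

Key step: step 5

Assumption: the 1-phenylethyl group is taken to shield one face of cation 8 (phenyl stacked over the allyl cation); the auxiliary enantiomer is chosen to deliver the ring configuration written for 9.

Convention for names: the α face of the seven-membered ring is the face of the bridge oxygen (it carries the C1 oxygen, the C6 oxygen and the C10 methyl of the target); the β face is the opposite one (C5 oxygen, C7–C11 bond). Axial and equatorial refer to the chair of the O–C1–C5–C6–C7–C8 ring; exo on C9/C10 means α.

**Route**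

Step 1
Reactants: 1 methyl 3-methylfuran-2-carboxylate
Product: 2 (3-methylfuran-2-yl)methanol
Conditions: LiAlH4, Et2O, 0 °C; aq. sodium potassium tartrate
Reagents that add atoms: none
Why: LiAlH4 reduction of the ester to the primary alcohol, the electron-rich furan being inert to hydride.

Step 2
Reactants: 2 (3-methylfuran-2-yl)methanol
Product: 3 tert-butyl[(3-methylfuran-2-yl)methoxy]diphenylsilane
Conditions: t-BuPh2SiCl, imidazole, DMF, 0 °C to rt
Reagents that add atoms: tert-butyl(chloro)diphenylsilane, CC(C)(C)[Si](Cl)(c1ccccc1)c1ccccc1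
Why: Silylation of a primary alcohol with a silyl chloride and imidazole; the bulky acid- and base-stable silyl ether is chosen to last until step 20.

Step 3
Reactants: 4 1,1-dimethoxypropan-2-one (3 equiv); 5 1-phenylethanol (the enantiomer that furnishes 9 in step 5)
Product: 6 1-methoxy-1-(1-phenylethoxy)propan-2-one (both acetal epimers)
Conditions: p-TsOH·H2O (cat.), cyclohexane, reflux through 5 Å molecular sieves (MeOH removed)
Reagents that add atoms: none
Why: Acid-catalysed transacetalisation driven by removal of methanol; excess 4 limits exchange to one methoxy group and the benzylic C–O bond of 5 is not broken, so its configuration is kept.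

Step 4
Reactants: 6 1-methoxy-1-(1-phenylethoxy)propan-2-one
Product: 7 triethyl{[3-methoxy-3-(1-phenylethoxy)prop-1-en-2-yl]oxy}silane (both acetal epimers)
Conditions: LiN(i-Pr)2, THF, −78 °C; Et3SiCl, −78 to 0 °C
Reagents that add atoms: chlorotriethylsilane, CC[Si](Cl)(CC)CC
Why: Kinetic deprotonation of the methyl ketone and O-silylation (silyl enol ether formation) take place at the CH3 group and not at the hindered acetal C–H.

Step 5
Reactants: 3 tert-butyl[(3-methylfuran-2-yl)methoxy]diphenylsilane; 7 triethylsilyl enol ether of the mixed acetal (1.5 equiv)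
Product: 9 oxa-bridged cycloadduct with C6 ketone and equatorial C5 1-phenylethoxy group, via alkoxy siloxyallyl cation triflate 8 (not isolated)
Conditions: Me3SiOTf (0.2 equiv), CH2Cl2, −95 °C; then Et3N
Reagents that add atoms: none
Why: Me3SiOTf abstracts the methoxy group of 7 to give the planar 1-alkoxy-2-siloxyallyl cation 8, whose vacant frontier orbital is largest at the unsubstituted terminus C7, so the free and most nucleophilic α-carbon of furan 3 (C8) bonds there first and the enol ether carbon C5 then closes onto the furan-derived oxocarbenium carbon C1, both bonds forming on one face of each partner. The closest known reaction is the low-temperature (4+3) cycloaddition of furans with chiral alkoxy siloxyallyl cations generated from mixed acetals, applied here to a 2,3-disubstituted furan. The seven-membered carbocycle, and with it the six-membered O–C1–C5–C6–C7–C8 ring of the oxabicycle, closes by intermolecular (4+3) cycloaddition whose second bond is a 7-exo-trig attack of the enol ether on the C1 oxocarbenium. C1 and C8 arise together from suprafacial addition across the furan α-carbons, their absolute sense is set by the phenyl group of the 1-phenylethyl ether shielding one face of 8, and C5 is set by the compact transition state that places the alkoxy group equatorial (β), which is also the thermodynamic position α to the ketone. The step needs regioselectivity (C5 to C1, C7 to C8), secured by first bond formation at the only unsubstituted furan α-carbon, and facial selectivity, secured by the auxiliary at −95 °C. Et3SiOTf released from the silylated ketone carries the chain, so the triflate is needed only in catalytic amount.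

Step 6
Reactants: 9 oxa-bridged cycloadduct; 10 tert-butyl bromoacetate
Product: 12 C7-equatorial (β) tert-butyl ester ketone, via axial C7 epimer 11 (not isolated)
Conditions: LiN(i-Pr)2, THF, −78 °C; 10, DMPU, −78 to −30 °C; then MeOH, DBU, 0 °C to rt
Reagents that add atoms: none
Why: Kinetic lithium enolate formation occurs at the C7 methylene, remote from the alkoxy-bearing and more hindered C5, SN2 alkylation by the bromoacetate from the exo face should give the axial epimer 11, and DBU then equilibrates C7 through the enol to the equatorial epimer 12 (ketone enolate alkylation, then thermodynamic epimerisation).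

Step 7
Reactants: 12 C7-equatorial tert-butyl ester ketone
Product: 13 axial (β) C6 alcohol, all-cis with the C5 and C7 substituents
Conditions: LiBH(s-Bu)3, THF, −78 °C; then NaBO3·4H2O, H2O, 0 °C
Reagents that add atoms: none
Why: The bulky hydride attacks the C6 ketone from the exo (α) face, away from the C9=C10 bridge, which sets the hydroxyl axial (diastereoselective ketone reduction); at −78 °C the alkoxide does not close onto the hindered tert-butyl ester.

Step 8
Reactants: 13 axial C6 alcohol
Product: 14 axial C6 methanesulfonate
Conditions: MsCl, Et3N, CH2Cl2, 0 °C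
Reagents that add atoms: methanesulfonyl chloride, CS(Cl)(=O)=O
Why: Mesylation (through sulfene, hence tolerant of the hindered axial alcohol) turns the C6 hydroxyl into a leaving group with retention.

Step 9
Reactants: 14 axial C6 methanesulfonate
Product: 16 C6-mesyloxy carboxylic acid, via trimethylsilyl ester 15 (not isolated)
Conditions: Me3SiOTf, 2,6-lutidine, CH2Cl2, 0 °C; aq. pH 5 work-up
Reagents that add atoms: none
Why: Silyl triflate-mediated cleavage of the tert-butyl ester (O-silylation and loss of the tert-butyl group as 2-methylpropene) under lutidine buffer leaves the benzylic ether, the silyl ether and the mesylate alone, and silyl ester 15 is hydrolysed on work-up.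

Step 10
Reactants: 16 C6-mesyloxy carboxylic acid
Product: 17 oxa-bridged trans-fused γ-lactone (C6–O equatorial, α)
Conditions: Cs2CO3, DMF, 50 °C
Reagents that add atoms: none
Why: The caesium carboxylate displaces the axial mesylate from the open exo face in a 5-exo-tet SN2 reaction (intramolecular carboxylate O-alkylation), which inverts C6 and gives the trans-fused diequatorial lactone.

Step 11
Reactants: 17 oxa-bridged trans-fused γ-lactone
Product: 19 C9 exo (α) alcohol with C10 methyl endo (β), via C9 alkylborane 18 (not isolated)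
Conditions: BH3·THF, THF, 0 °C to rt; then NaBO3·4H2O, THF–H2O, rt
Reagents that add atoms: sodium perborate, [Na+].[O-]OB=O
Why: Hydroboration–oxidation: borane adds to the trisubstituted C9=C10 alkene from the exo face with boron on the less substituted C9 and much faster than it reduces the lactone, so the hydroxyl is exo and the C10 methyl endo (corrected in step 18).

Step 12
Reactants: 19 C9 exo alcohol
Product: 20 C9 triethylsilyl ether
Conditions: Et3SiCl, imidazole, DMF, rt
Reagents that add atoms: chlorotriethylsilane, CC[Si](Cl)(CC)CC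
Why: Silylation protects the C9 hydroxyl as an ether that tolerates enolate chemistry and hydrogenolysis and can later be removed without touching the t-BuPh2Si ether.

Step 13
Reactants: 20 C9 triethylsilyl ether
Product: 21 C11 dimethylaminomethyl lactone (C11 epimers)
Conditions: LiN(i-Pr)2, THF, −78 °C; Me2N=CH2 I, −78 to 0 °C
Reagents that add atoms: N,N-dimethylmethyleneiminium iodide, C[N+](C)=C.[I-]
Why: Mannich reaction of the lactone lithium enolate with the preformed iminium salt places the future methylene carbon on C11 in a form inert to hydrogenation, SmI2 and organochromium reagents; the C11 configuration is irrelevant because it is destroyed in step 24.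

Step 14
Reactants: 21 C11 dimethylaminomethyl lactone
Product: 22 C5 alcohol
Conditions: H2 (1 atm), Pd(OH)2/C, AcOH (2 equiv), EtOAc, rt
Reagents that add atoms: none
Why: Hydrogenolysis of the benzylic C–O bond frees the C5 hydroxyl; acetic acid keeps the amine protonated so that it does not poison the catalyst, and no alkene is left to reduce.

Step 15
Reactants: 22 C5 alcohol; 23 (R)-2-methylbutanoic acid
Product: 24 C5 (R)-2-methylbutanoate
Conditions: DCC, DMAP, CH2Cl2, 0 °C to rt
Reagents that add atoms: none
Why: Steglich esterification (carbodiimide activation, DMAP acyl transfer) acylates the only free hydroxyl under conditions in which the α-centre of 23 should not epimerise.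

Step 16
Reactants: 24 C5 (R)-2-methylbutanoate
Product: 25 C9 alcohol
Conditions: HF·pyridine, pyridine, THF, 0 °C
Reagents that add atoms: none
Why: Buffered HF·pyridine removes the secondary triethylsilyl ether much faster than the primary t-BuPh2Si ether (selective desilylation).

Step 17
Reactants: 25 C9 alcohol
Product: 26 C9 ketone with C10 methyl endo (β)
Conditions: (COCl)2, DMSO, CH2Cl2, −78 °C; Et3N, −78 to 0 °C
Reagents that add atoms: none
Why: Swern oxidation converts the C9 alcohol into the ketone without affecting the tertiary amine, the esters or the silyl ether.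

Step 18
Reactants: 26 C9 ketone with C10 methyl endo
Product: 27 C9 ketone with C10 methyl exo (α)
Conditions: DBU (0.1 equiv), CH2Cl2, 0 °C to rt
Reagents that add atoms: none
Why: Amine-base epimerisation through the C9 enol moves the C10 methyl from the endo face, where it clashes with the axial C6 hydrogen of the three-carbon bridge, to the favoured exo face; catalytic DBU at low temperature is chosen to hold back β-elimination of the bridge oxygen and epimerisation of the side-chain ester.

Step 19
Reactants: 27 C9 ketone with C10 methyl exo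
Product: 28 ring-opened cycloheptanone with free C1 tertiary hydroxyl and C8 methylene
Conditions: SmI2, THF–MeOH, −78 °C
Reagents that add atoms: none
Why: SmI2 (divalent samarium) reduces the C9 ketone by single-electron transfer, the adjacent C8–O bond fragments (reductive cleavage of an α-alkoxy ketone, helped by release of bicyclic strain) and methanol protonates C8, which frees the C1 hydroxyl with its configuration and leaves C10 untouched because enolisation lies on the C8 side.

Step 20
Reactants: 28 ring-opened cycloheptanone
Product: 29 C1 hydroxymethyl diol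
Conditions: HF·pyridine, THF, 0 °C to rt
Reagents that add atoms: none
Why: Fluoride-induced desilylation under acidic conditions, which do not trigger retro-aldol cleavage of the β-hydroxy ketone, frees the primary alcohol.

Step 21
Reactants: 29 C1 hydroxymethyl diol
Product: 30 α-hydroxy aldehyde
Conditions: SO3·pyridine, DMSO, i-Pr2NEt, CH2Cl2, 0 °C
Reagents that add atoms: none
Why: Parikh–Doering oxidation (activated DMSO) takes the primary alcohol to the aldehyde; the tertiary hydroxyl cannot be oxidised and activated DMSO does not cleave the 1,2-diol.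

Step 22
Reactants: 30 α-hydroxy aldehyde; 31 (E)-1-bromoprop-1-ene
Product: 32 allylic alcohol (carbinol epimers)
Conditions: CrCl2, NiCl2 (cat.), DMF, rt
Reagents that add atoms: none
Why: Nozaki–Hiyama–Kishi coupling: the alkenylchromium species (trivalent chromium) formed from 31 under NiCl2 catalysis adds to the aldehyde only, leaving ketone, lactone and ester untouched and keeping the (E) geometry; the new carbinol centre is a mixture that is removed in step 23.

Step 23
Reactants: 32 allylic alcohol
Product: 33 amino (E)-enone
Conditions: SO3·pyridine, DMSO, i-Pr2NEt, CH2Cl2, 0 °C to rt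
Reagents that add atoms: none
Why: Parikh–Doering oxidation of the secondary allylic alcohol gives the (E)-enone, the tertiary hydroxyl and the amine being unaffected.

Step 24
Reactants: 33 amino (E)-enone
Product: 35 CNP0153197.3, via trimethylammonium iodide 34 (not isolated)
Conditions: MeI, THF, rt; then aq. NaHCO3, EtOAc, rt
Reagents that add atoms: none
Why: Exhaustive N-methylation gives ammonium salt 34, and bicarbonate removes the acidic C11 proton so that trimethylamine is lost (Hofmann-type E1cB elimination), which unveils the α-methylene lactone under conditions mild enough for the β-hydroxy ketone and the enone.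

**Compound list**

1 | methyl 3-methylfuran-2-carboxylate | COC(=O)c1occc1C | starting material
2 | (3-methylfuran-2-yl)methanol | Cc1ccoc1CO | intermediate
3 | tert-butyl[(3-methylfuran-2-yl)methoxy]diphenylsilane | Cc1ccoc1CO[Si](c2ccccc2)(c3ccccc3)C(C)(C)C | intermediate
4 | 1,1-dimethoxypropan-2-one | CC(=O)C(OC)OC | starting material
5 | 1-phenylethanol (one enantiomer; the auxiliary is drawn without its configuration here and in all compounds that carry it) | CC(O)c1ccccc1 | starting material
6 | 1-methoxy-1-(1-phenylethoxy)propan-2-one, acetal carbon unassigned | CC(=O)C(OC)OC(C)c1ccccc1 | intermediate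
7 | triethyl{[3-methoxy-3-(1-phenylethoxy)prop-1-en-2-yl]oxy}silane, acetal carbon unassigned | C=C(O[Si](CC)(CC)CC)C(OC)OC(C)c1ccccc1 | intermediate
8 | 1-(1-phenylethoxy)-2-(triethylsiloxy)allyl cation, triflate salt | C=C(O[Si](CC)(CC)CC)C=[O+]C(C)c1ccccc1.[O-]S(=O)(=O)C(F)(F)F | intermediate (not isolated)
9 | 8-oxabicyclo[3.2.1]oct-6-en-3-one cycloadduct: oxygen bridge C1–O–C8 on the α face, C1 CH2OSi(t-Bu)Ph2, C9=C10 alkene with methyl on C10, C6 ketone, C5 β (equatorial) 1-phenylethoxy | O=C1C[C@@H]2O[C@@](CO[Si](c3ccccc3)(c3ccccc3)C(C)(C)C)(C(C)=C2)[C@H]1OC(C)c1ccccc1 | intermediate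
10 | tert-butyl bromoacetate | CC(C)(C)OC(=O)CBr | starting material
11 | as 9 with CH2CO2t-Bu on C7, α (axial) | O=C1[C@H](CC(=O)OC(C)(C)C)[C@@H]2O[C@@](CO[Si](c3ccccc3)(c3ccccc3)C(C)(C)C)(C(C)=C2)[C@H]1OC(C)c1ccccc1 | intermediate (not isolated)
12 | as 9 with CH2CO2t-Bu on C7, β (equatorial) | O=C1[C@@H](CC(=O)OC(C)(C)C)[C@@H]2O[C@@](CO[Si](c3ccccc3)(c3ccccc3)C(C)(C)C)(C(C)=C2)[C@H]1OC(C)c1ccccc1 | intermediate
13 | C6 β (axial) alcohol of 12, C5 O, C6 OH and C7 C all cis | O[C@H]1[C@@H](CC(=O)OC(C)(C)C)[C@@H]2O[C@@](CO[Si](c3ccccc3)(c3ccccc3)C(C)(C)C)(C(C)=C2)[C@H]1OC(C)c1ccccc1 | intermediate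
14 | C6 β (axial) methanesulfonate of 13 | CS(=O)(=O)O[C@H]1[C@@H](CC(=O)OC(C)(C)C)[C@@H]2O[C@@](CO[Si](c3ccccc3)(c3ccccc3)C(C)(C)C)(C(C)=C2)[C@H]1OC(C)c1ccccc1 | intermediate
15 | trimethylsilyl ester corresponding to 14 | CS(=O)(=O)O[C@H]1[C@@H](CC(=O)O[Si](C)(C)C)[C@@H]2O[C@@](CO[Si](c3ccccc3)(c3ccccc3)C(C)(C)C)(C(C)=C2)[C@H]1OC(C)c1ccccc1 | intermediate (not isolated)
16 | carboxylic acid corresponding to 14 | CS(=O)(=O)O[C@H]1[C@@H](CC(=O)O)[C@@H]2O[C@@](CO[Si](c3ccccc3)(c3ccccc3)C(C)(C)C)(C(C)=C2)[C@H]1OC(C)c1ccccc1 | intermediate
17 | oxa-bridged trans-fused γ-lactone: C6–O α (equatorial), C7–C11 β, C9=C10 alkene, C5 β 1-phenylethoxy | C1C(=O)O[C@@H]2[C@@H]1[C@@H]3O[C@@](CO[Si](c4ccccc4)(c4ccccc4)C(C)(C)C)(C(C)=C3)[C@H]2OC(C)c5ccccc5 | intermediate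
18 | C9 α (exo) alkylborane of 17, C10 methyl β | C1C(=O)O[C@@H]2[C@@H]1[C@@H]3O[C@@](CO[Si](c4ccccc4)(c4ccccc4)C(C)(C)C)([C@H](C)[C@H]3B)[C@H]2OC(C)c5ccccc5 | intermediate (not isolated)
19 | C9 α (exo) alcohol, C10 methyl β (endo) | C1C(=O)O[C@@H]2[C@@H]1[C@@H]3O[C@@](CO[Si](c4ccccc4)(c4ccccc4)C(C)(C)C)([C@H](C)[C@H]3O)[C@H]2OC(C)c5ccccc5 | intermediate
20 | C9 triethylsilyl ether of 19 | C1C(=O)O[C@@H]2[C@@H]1[C@@H]3O[C@@](CO[Si](c4ccccc4)(c4ccccc4)C(C)(C)C)([C@H](C)[C@H]3O[Si](CC)(CC)CC)[C@H]2OC(C)c5ccccc5 | intermediate
21 | 20 with CH2NMe2 on C11 (C11 unassigned) | CN(C)CC1C(=O)O[C@@H]2[C@@H]1[C@@H]3O[C@@](CO[Si](c4ccccc4)(c4ccccc4)C(C)(C)C)([C@H](C)[C@H]3O[Si](CC)(CC)CC)[C@H]2OC(C)c5ccccc5 | intermediate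
22 | 21 with free C5 β hydroxyl | CN(C)CC1C(=O)O[C@@H]2[C@@H]1[C@@H]3O[C@@](CO[Si](c4ccccc4)(c4ccccc4)C(C)(C)C)([C@H](C)[C@H]3O[Si](CC)(CC)CC)[C@H]2O | intermediate
23 | (R)-2-methylbutanoic acid | CC[C@@H](C)C(=O)O | starting material
24 | C5 (R)-2-methylbutanoate of 22 | CN(C)CC1C(=O)O[C@@H]2[C@@H]1[C@@H]3O[C@@](CO[Si](c4ccccc4)(c4ccccc4)C(C)(C)C)([C@H](C)[C@H]3O[Si](CC)(CC)CC)[C@H]2OC(=O)[C@H](C)CC | intermediate
25 | 24 with free C9 α hydroxyl | CN(C)CC1C(=O)O[C@@H]2[C@@H]1[C@@H]3O[C@@](CO[Si](c4ccccc4)(c4ccccc4)C(C)(C)C)([C@H](C)[C@H]3O)[C@H]2OC(=O)[C@H](C)CC | intermediate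
26 | oxa-bridged C9 ketone, C10 methyl β (endo) | CN(C)CC1C(=O)O[C@@H]2[C@@H]1[C@@H]3O[C@@](CO[Si](c4ccccc4)(c4ccccc4)C(C)(C)C)([C@H](C)C3=O)[C@H]2OC(=O)[C@H](C)CC | intermediate
27 | oxa-bridged C9 ketone, C10 methyl α (exo) | CN(C)CC1C(=O)O[C@@H]2[C@@H]1[C@@H]3O[C@@](CO[Si](c4ccccc4)(c4ccccc4)C(C)(C)C)([C@@H](C)C3=O)[C@H]2OC(=O)[C@H](C)CC | intermediate
28 | cycloheptanone with C1 α tertiary hydroxyl, C1 CH2OSi(t-Bu)Ph2, C8 methylene, C10 α methyl, C5 β ester, trans lactone with CH2NMe2 on C11 | CN(C)CC1C(=O)O[C@@H]2[C@@H]1CC(=O)[C@H](C)[C@@](O)(CO[Si](c3ccccc3)(c3ccccc3)C(C)(C)C)[C@H]2OC(=O)[C@H](C)CC | intermediate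
29 | 28 with free CH2OH on C1 | CN(C)CC1C(=O)O[C@@H]2[C@@H]1CC(=O)[C@H](C)[C@@](O)(CO)[C@H]2OC(=O)[C@H](C)CC | intermediate
30 | 29 with CHO on C1 | CN(C)CC1C(=O)O[C@@H]2[C@@H]1CC(=O)[C@H](C)[C@@](O)(C=O)[C@H]2OC(=O)[C@H](C)CC | intermediate
31 | (E)-1-bromoprop-1-ene | C/C=C/Br | starting material
32 | 30 with CH(OH)–CH=CH–CH3 (E) on C1, carbinol unassigned | CN(C)CC1C(=O)O[C@@H]2[C@@H]1CC(=O)[C@H](C)[C@@](O)(C(O)/C=C/C)[C@H]2OC(=O)[C@H](C)CC | intermediate
33 | 32 oxidised to the (E)-but-2-enoyl ketone | CN(C)CC1C(=O)O[C@@H]2[C@@H]1CC(=O)[C@H](C)[C@@](O)(C(=O)/C=C/C)[C@H]2OC(=O)[C@H](C)CC | intermediate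
34 | trimethylammonium iodide of 33 | C[N+](C)(C)CC1C(=O)O[C@@H]2[C@@H]1CC(=O)[C@H](C)[C@@](O)(C(=O)/C=C/C)[C@H]2OC(=O)[C@H](C)CC.[I-] | intermediate (not isolated)
35 | CNP0153197.3 | C=C1C(=O)O[C@@H]2[C@@H]1CC(=O)[C@H](C)[C@@](O)(C(=O)/C=C/C)[C@H]2OC(=O)[C@H](C)CC | target

**Summary**

Total step count: 24. Longest linear sequence: 22 steps (from 1 through steps 1, 2 and 5 to 24; the branch from 4 and 5 is equally long).

Steps most likely to fail:

1. Step 5. The 3-methyl group activates the substituted α-carbon of the furan and may erode regiocontrol; the first-formed adduct may lose a proton instead of closing at the fully substituted C1 (substitution in place of cycloaddition); facial discrimination by the auxiliary may be weak with this hindered furan. The fallback sets out from 5 and 3 and comes back at 9; it generates the three-carbon partner as a neutral oxyallyl species from an α-chloro ketone instead of as a cation from an acetal. Alcohol 5 (whichever enantiomer favours 9) is O-alkylated with epichlorohydrin (NaH, DMF) to 2-[(1-phenylethoxy)methyl]oxirane F1. The epoxide is opened with LiCl and AcOH in THF to 1-chloro-3-(1-phenylethoxy)propan-2-ol F2. Swern oxidation gives 1-chloro-3-(1-phenylethoxy)propan-2-one F3. Dehydrochlorination of F3 with Et3N in CF3CH2OH at rt in the presence of 3 should give the (4+3) adduct by a more concerted addition that is less prone to proton loss. Facial control is expected to be weaker at this temperature, so 9 would form together with the ring-diastereomeric cycloadduct F4 and be separated from it by chromatography.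

2. Step 10. E2 elimination of the axial mesylate, which has antiperiplanar axial hydrogens on C5 and C7, may outpace the intramolecular displacement. The fallback sets out from 13 and comes back at 17; it inverts C6 under non-basic conditions and closes the lactone by acyl substitution with retention. Mitsunobu reaction of 13 with 4-nitrobenzoic acid, PPh3 and DIAD in toluene gives the inverted equatorial C6 4-nitrobenzoate F5. Methanolysis (K2CO3, MeOH) frees the equatorial C6 alcohol F6. This alcohol closes onto the neighbouring tert-butyl ester, in the same medium or on warming with catalytic PPTS in toluene, to give 17.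

3. Step 22. Addition of the alkenylchromium reagent to the neopentyl-type aldehyde may be slow, so that retro-aldol cleavage or α-ketol shift of the hydroxy aldehyde, or loss of alkene geometry, competes. The fallback sets out from 30 and comes back at 33; it bypasses 32 and step 23. Barbier allylation of 30 with allyl bromide and indium metal (zerovalent indium) in THF–H2O, which is selective for aldehydes over ketones, gives the homoallylic alcohol F7. Parikh–Doering oxidation gives the β,γ-unsaturated ketone F8. Catalytic DBU in CH2Cl2 moves the double bond into conjugation and gives the (E)-enone 33.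

**Further compounds**

F1 | step 5 | 2-[(1-phenylethoxy)methyl]oxirane, epoxide carbon unassigned | CC(OCC1CO1)c1ccccc1
F2 | step 5 | 1-chloro-3-(1-phenylethoxy)propan-2-ol, carbinol unassigned | CC(OCC(O)CCl)c1ccccc1
F3 | step 5 | 1-chloro-3-(1-phenylethoxy)propan-2-one | CC(OCC(=O)CCl)c1ccccc1
F4 | step 5 | ring diastereomer of 9 (C1, C5 and C8 inverted, auxiliary unchanged) | O=C1C[C@H]2O[C@](CO[Si](c3ccccc3)(c3ccccc3)C(C)(C)C)(C(C)=C2)[C@@H]1OC(C)c1ccccc1
F5 | step 10 | C6 α (equatorial) 4-nitrobenzoate, C6 epimer series of 13 | O=C(O[C@@H]1[C@@H](CC(=O)OC(C)(C)C)[C@@H]2O[C@@](CO[Si](c3ccccc3)(c3ccccc3)C(C)(C)C)(C(C)=C2)[C@H]1OC(C)c1ccccc1)c1ccc(cc1)[N+](=O)[O-]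
F6 | step 10 | C6 α (equatorial) alcohol, C6 epimer of 13 | O[C@@H]1[C@@H](CC(=O)OC(C)(C)C)[C@@H]2O[C@@](CO[Si](c3ccccc3)(c3ccccc3)C(C)(C)C)(C(C)=C2)[C@H]1OC(C)c1ccccc1
F7 | step 22 | homoallylic alcohol, 30 with CH(OH)CH2CH=CH2 on C1, carbinol unassigned | CN(C)CC1C(=O)O[C@@H]2[C@@H]1CC(=O)[C@H](C)[C@@](O)(C(O)CC=C)[C@H]2OC(=O)[C@H](C)CC
F8 | step 22 | β,γ-unsaturated ketone, but-3-enoyl group on C1 | CN(C)CC1C(=O)O[C@@H]2[C@@H]1CC(=O)[C@H](C)[C@@](O)(C(=O)CC=C)[C@H]2OC(=O)[C@H](C)CC
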